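The seven-membered ring is disconnected between the ring-fusion carbon C5 and the oxygen-bearing carbon C6. An intramolecular Nozaki–Hiyama–Kishi reaction joins an alkenyl triflate carbon of a cyclopentene (C5) to a tethered aldehyde (C6): one operation closes the cycloheptene ring and creates the C6 carbinol while C5 stays trigonal. The step exploits the 1,3-dioxygenated array C4–C5–C6 that spans the five- and seven-membered rings: the surviving C4=C5 alkene later takes hydrogen at C5 anti to the C1 methyl and oxygen at C4, and the C4 ketone then accepts isopropyl cis to C5–H. The precursor is a cyclopentenyl triflate whose quaternary carbon carries a (Z)-3-methyl-5-oxopent-2-enyl chain.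

Key step: step 8

Remark: bicyclic compounds are numbered as daucanes (C1 methyl-bearing ring-fusion carbon, C2–C3 cyclopentane CH2, C4 carbinol carbon, C5 ring-fusion CH, C6 ester-bearing carbon, C7 CH2, C8 methyl-bearing and C9 epoxide carbons, C10 CH2). α is the face of C5–H in the target and β that of the C1 methyl. Solutions of (2-ethoxy-2-oxoethyl)zinc bromide and of isopropylmagnesium chloride are taken as commercial.

Step 1
Reactants: 1 but-2-yn-1-ol
Product: 3 (2Z)-3-iodobut-2-en-1-ol, via cyclic alkenylaluminate 2 (not isolated)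
Conditions: NaAlH2(OCH2CH2OMe)2 (Red-Al), Et2O, 0 to 25 °C; then I2, THF, −78 °C; aq. Na2S2O3
Reagents that add atoms: iodine, SMILES II
Why: trans-Hydroalumination of the propargylic alcohol gives a five-membered alkenylaluminate with aluminium on C3 cis to the CH2O group, and iodinolysis with retention should fix the (Z)-alkenyl iodide (hydroalumination–iodination).

Step 2
Reactants: 3 (2Z)-3-iodobut-2-en-1-ol
Product: 4 (2Z)-1-bromo-3-iodobut-2-ene
Conditions: CBr4, PPh3, CH2Cl2, 0 °C
Reagents that add atoms: tetrabromomethane, SMILES BrC(Br)(Br)Br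
Why: The Appel reaction converts the primary allylic alcohol into the bromide under neutral conditions that leave the alkenyl iodide and its geometry untouched.

Step 3
Reactants: 5 2-methylcyclopentan-1-one
Product: 6 2-methylcyclopent-1-en-1-yl acetate
Conditions: isopropenyl acetate, TsOH (cat.), reflux, acetone distilled off
Reagents that add atoms: isopropenyl acetate, SMILES CC(=C)OC(C)=O
Why: Acid-catalysed enol ester exchange under equilibrating conditions should favour the more substituted enol acetate, which fixes the site of the later alkylation (enol acetate formation).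

Step 4
Reactants: 6 2-methylcyclopent-1-en-1-yl acetate; 4 (2Z)-1-bromo-3-iodobut-2-ene
Product: 8 (2R)-2-[(2Z)-3-iodobut-2-en-1-yl]-2-methylcyclopentan-1-one, via tin enolate 7 (not isolated)
Conditions: Bu3SnOMe, neat, 25 °C, then vacuum; then 4, chloro[(R,R)-N,N′-bis(3,5-di-tert-butylsalicylidene)cyclohexane-1,2-diaminato]chromium (10 mol %), benzene, 0 °C
Reagents that add atoms: none
Why: Bu3SnOMe converts the enol acetate into the tetrasubstituted tributyltin enolate, and its SN2 alkylation by the allylic bromide inside the chiral chromium salen Lewis acid should set the quaternary C1 centre as R (catalytic enantioselective tin-enolate alkylation; the mirror-image catalyst is taken if the sense of induction demands it).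

Step 5
Reactants: 8 (2R)-2-[(2Z)-3-iodobut-2-en-1-yl]-2-methylcyclopentan-1-one
Product: 10 (5R)-5-[(2Z)-3-iodobut-2-en-1-yl]-5-methylcyclopent-1-en-1-yl trifluoromethanesulfonate, via potassium enolate 9 (not isolated)
Conditions: KN(SiMe3)2, THF, −78 °C; then PhNTf2, −78 to 0 °C
Reagents that add atoms: N-phenylbis(trifluoromethanesulfonimide), SMILES O=S(=O)(N(c1ccccc1)S(=O)(=O)C(F)(F)F)C(F)(F)F
Why: The ketone has α-hydrogens only at C4, so a single enolate forms and O-sulfonylation gives the C5 alkenyl triflate (enol triflate formation).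

Step 6
Reactants: 10 (5R)-5-[(2Z)-3-iodobut-2-en-1-yl]-5-methylcyclopent-1-en-1-yl trifluoromethanesulfonate; 11 (2-ethoxy-2-oxoethyl)zinc bromide
Product: 12 ethyl (3Z)-3-methyl-5-[(1R)-1-methyl-2-{[(trifluoromethyl)sulfonyl]oxy}cyclopent-2-en-1-yl]pent-3-enoate
Conditions: Pd(PPh3)4 (5 mol %), THF–DMPU, 40 °C
Reagents that add atoms: none
Why: Palladium should insert into the alkenyl C–I bond much faster than into the hindered alkenyl triflate next to the quaternary carbon, and Negishi coupling with the Reformatsky reagent proceeds with retention of the (Z) geometry to append C7 and C6.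

Step 7
Reactants: 12 ethyl (3Z)-3-methyl-5-[(1R)-1-methyl-2-{[(trifluoromethyl)sulfonyl]oxy}cyclopent-2-en-1-yl]pent-3-enoate
Product: 14 (5R)-5-methyl-5-[(2Z)-3-methyl-5-oxopent-2-en-1-yl]cyclopent-1-en-1-yl trifluoromethanesulfonate, via aluminium hemiacetal 13 (not isolated)
Conditions: iBu2AlH (1.05 equiv), CH2Cl2, −78 °C; MeOH, then aq. KNaC4H4O6; used at once
Reagents that add atoms: none
Why: At −78 °C the tetrahedral aluminium hemiacetal is stable and releases the aldehyde only on work-up (iBu2AlH half-reduction), and the neutral conditions should keep the β,γ-alkene out of conjugation.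

Step 8
Reactants: 14 (5R)-5-methyl-5-[(2Z)-3-methyl-5-oxopent-2-en-1-yl]cyclopent-1-en-1-yl trifluoromethanesulfonate
Product: 16 (4S,8aR)-6,8a-dimethyl-1,2,4,5,8,8a-hexahydroazulen-4-ol, via alkenylchromium dichloride 15 (not isolated)
Conditions: CrCl2 (8 equiv), NiCl2 (2 mol %), DMSO–THF, 25 °C, 0.005 M, slow addition of 14
Reagents that add atoms: none
Why: Zerovalent nickel, formed from NiCl2 and CrCl2, inserts into the alkenyl C–OTf bond, transmetalation gives alkenylchromium 15 (trivalent chromium), and this adds to the chromium-coordinated aldehyde through a four-centre transition state. This is an intramolecular Nozaki–Hiyama–Kishi reaction. The seven-membered ring closes by 7-exo-trig attack of C5 on the carbonyl carbon C6, helped by the (Z)-C8=C9 alkene, which holds C7 and C10 on the same side. The new stereocentre C6 is controlled by the quaternary C1: in the folded transition state the chromium-bound oxygen should turn outward, toward the vinylic C4–H and away from the C1 methyl, which corresponds to 6S. The step needs chemoselective addition to the aldehyde in the presence of acidic α-hydrogens and a skipped alkene, which the low basicity of organochromium reagents secures, and high dilution to suppress intermolecular coupling. C5 stays trigonal, so the ring fusion is not decided in the ring closure.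

Step 9
Reactants: 16 (4S,8aR)-6,8a-dimethyl-1,2,4,5,8,8a-hexahydroazulen-4-ol; 17 4-methoxybenzoyl chloride
Product: 18 (4S,8aR)-6,8a-dimethyl-1,2,4,5,8,8a-hexahydroazulen-4-yl 4-methoxybenzoate
Conditions: Et3N, DMAP (cat.), CH2Cl2, 0 to 25 °C
Reagents that add atoms: none
Why: DMAP-catalysed acyl transfer esterifies the secondary allylic alcohol without touching the C6 configuration and at the same time protects this oxygen for the next steps.

Step 10
Reactants: 18 (4S,8aR)-6,8a-dimethyl-1,2,4,5,8,8a-hexahydroazulen-4-yl 4-methoxybenzoate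
Product: 19 8α,9α-epoxide of 18 [(1R,6S,8R,9S)]
Conditions: mCPBA (1.05 equiv), NaHCO3, CH2Cl2, 0 °C
Reagents that add atoms: 3-chloroperoxybenzoic acid, SMILES OOC(=O)c1cccc(Cl)c1
Why: Prilezhaev epoxidation should take the C8=C9 alkene, because C4=C5 is deactivated by the allylic ester and shielded by the quaternary C1, and attack anti to the axial C1 methyl should give the α-epoxide.

Step 11
Reactants: 19 8α,9α-epoxide of 18
Product: 21 4α-hydroxy-5α-H epoxy ester [(1R,4R,5R,6S,8R,9S)], via C4 alkylborane 20 (not isolated)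
Conditions: BH3·THF, THF, 0 °C; then NaBO3·4H2O, H2O, 25 °C
Reagents that add atoms: sodium perborate, SMILES [Na+].[Na+].O[B-]1(O)OO[B-](O)(O)OO1
Why: Hydroboration puts boron on the less substituted C4 and hydrogen on C5 by syn addition from the face opposite the angular C1 methyl, which sets the trans ring fusion, and perborate oxidation with retention spares the ester and the epoxide (hydroboration–oxidation).

Step 12
Reactants: 21 4α-hydroxy-5α-H epoxy ester
Product: 22 C4 ketone of 21 [(1R,5S,6S,8R,9S)]
Conditions: Dess–Martin periodinane, NaHCO3, CH2Cl2, 0 to 25 °C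
Reagents that add atoms: none
Why: Dess–Martin oxidation under buffered, non-basic conditions should give the ketone without epimerising C5 or eliminating the β-acyloxy group.

Step 13
Reactants: 22 C4 ketone of 21; 23 isopropylmagnesium chloride
Product: 24 (1R,4R,5S,6S,8R,9S)-8α,9α-epoxy-4β-hydroxydaucan-6α-yl 4-methoxybenzoate (CNP0235939.1)
Conditions: anhydrous CeCl3, THF, −78 °C; AcOH quench at −78 °C
Reagents that add atoms: none
Why: The weakly basic organocerium reagent should add to the ketone and not to the aryl ester, from the α face of the cyclopentanone, which is opposite both the C6 carbon on C5 and the C1 methyl, so that isopropyl enters cis to C5–H and the tertiary hydroxyl ends up β (organocerium 1,2-addition).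

Compound list
1 | but-2-yn-1-ol | CC#CCO | starting material
2 | cyclic alkenylaluminate (sodium 2,2-bis(2-methoxyethoxy)-3-methyl-2,5-dihydro-1,2-oxaluminol-2-uide) | CC1=CCO[Al-]1(OCCOC)OCCOC.[Na+] | intermediate (not isolated)
3 | (2Z)-3-iodobut-2-en-1-ol | C/C(I)=C/CO | intermediate
4 | (2Z)-1-bromo-3-iodobut-2-ene | C/C(I)=C/CBr | intermediate
5 | 2-methylcyclopentan-1-one (racemic) | CC1CCCC1=O | starting material
6 | 2-methylcyclopent-1-en-1-yl acetate | CC(=O)OC1=C(C)CCC1 | intermediate
7 | tin enolate, tributyl[(2-methylcyclopent-1-en-1-yl)oxy]stannane | CCCC[Sn](CCCC)(CCCC)OC1=C(C)CCC1 | intermediate (not isolated)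
8 | (2R)-2-[(2Z)-3-iodobut-2-en-1-yl]-2-methylcyclopentan-1-one | C/C(I)=C/C[C@@]1(C)CCCC1=O | intermediate
9 | potassium (5R)-5-[(2Z)-3-iodobut-2-en-1-yl]-5-methylcyclopent-1-en-1-olate | C/C(I)=C/C[C@@]1(C)CCC=C1[O-].[K+] | intermediate (not isolated)
10 | (5R)-5-[(2Z)-3-iodobut-2-en-1-yl]-5-methylcyclopent-1-en-1-yl trifluoromethanesulfonate | C/C(I)=C/C[C@@]1(C)CCC=C1OS(=O)(=O)C(F)(F)F | intermediate
11 | (2-ethoxy-2-oxoethyl)zinc bromide | CCOC(=O)C[Zn]Br | starting material
12 | ethyl (3Z)-3-methyl-5-[(1R)-1-methyl-2-{[(trifluoromethyl)sulfonyl]oxy}cyclopent-2-en-1-yl]pent-3-enoate | CCOC(=O)C/C(C)=C\C[C@@]1(C)CCC=C1OS(=O)(=O)C(F)(F)F | intermediate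
13 | aluminium hemiacetal of 12 (1-ethoxy-1-(diisobutylaluminoxy) derivative) | CCOC(O[Al](CC(C)C)CC(C)C)C/C(C)=C\C[C@@]1(C)CCC=C1OS(=O)(=O)C(F)(F)F | intermediate (not isolated)
14 | (5R)-5-methyl-5-[(2Z)-3-methyl-5-oxopent-2-en-1-yl]cyclopent-1-en-1-yl trifluoromethanesulfonate | O=CC/C(C)=C\C[C@@]1(C)CCC=C1OS(=O)(=O)C(F)(F)F | intermediate
15 | dichloro{(5R)-5-methyl-5-[(2Z)-3-methyl-5-oxopent-2-en-1-yl]cyclopent-1-en-1-yl}chromium | O=CC/C(C)=C\C[C@@]1(C)CCC=C1[Cr](Cl)Cl | intermediate (not isolated)
16 | (4S,8aR)-6,8a-dimethyl-1,2,4,5,8,8a-hexahydroazulen-4-ol | O[C@H]1CC(C)=CC[C@@]2(C)CCC=C12 | intermediate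
17 | 4-methoxybenzoyl chloride | COc1ccc(C(Cl)=O)cc1 | starting material
18 | (4S,8aR)-6,8a-dimethyl-1,2,4,5,8,8a-hexahydroazulen-4-yl 4-methoxybenzoate | COc1ccc(C(=O)O[C@H]2CC(C)=CC[C@@]3(C)CCC=C23)cc1 | intermediate
19 | 8α,9α-epoxide of 18, (1R,6S,8R,9S), C4=C5 alkene retained | COc1ccc(C(=O)O[C@H]2C[C@@]3(C)O[C@H]3C[C@@]3(C)CCC=C23)cc1 | intermediate
20 | C4 alkylborane of 19 (BH2 on C4 α, H on C5 α) | COc1ccc(C(=O)O[C@H]2C[C@@]3(C)O[C@H]3C[C@@]3(C)CC[C@@H](B)[C@H]23)cc1 | intermediate (not isolated)
21 | trans-fused 4α-alcohol, (1R,4R,5R,6S,8R,9S)-8,9-epoxy-4-hydroxy 6-(4-methoxybenzoate) | COc1ccc(C(=O)O[C@H]2C[C@@]3(C)O[C@H]3C[C@@]3(C)CC[C@@H](O)[C@H]23)cc1 | intermediate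
22 | trans-fused C4 ketone, (1R,5S,6S,8R,9S)-8,9-epoxy-4-oxo 6-(4-methoxybenzoate) | COc1ccc(C(=O)O[C@H]2C[C@@]3(C)O[C@H]3C[C@@]3(C)CCC(=O)[C@H]23)cc1 | intermediate
23 | isopropylmagnesium chloride | CC(C)[Mg]Cl | starting material
24 | (1R,4R,5S,6S,8R,9S)-8α,9α-epoxy-4β-hydroxydaucan-6α-yl 4-methoxybenzoate (CNP0235939.1) | COc1ccc(C(=O)O[C@H]2C[C@@]3(C)O[C@H]3C[C@@]3(C)CC[C@@](O)(C(C)C)[C@H]23)cc1 | target

Total step count: 13. Longest linear sequence: 12 steps (steps 1, 2 and 4 to 13, from 1); step 3 is a one-step side branch that prepares 6 from 5.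

Steps most likely to fail

Step 8: the aldehyde may be attacked on both faces, so that the C6 epimer forms in quantity. The fallback sets out from 14. The cyclisation product is carried on as the epimer mixture that contains (4R,8aR)-6,8a-dimethyl-1,2,4,5,8,8a-hexahydroazulen-4-ol F1. Oxidation with Dess–Martin periodinane (NaHCO3, CH2Cl2) gives the conjugated enone (8aR)-6,8a-dimethyl-1,2,8,8a-tetrahydroazulen-4(5H)-one F2, in which the skipped C8=C9 alkene stays in place. Corey–Bakshi–Shibata reduction with the (R)-methyl oxazaborolidine and BH3·SMe2 should then set 6S by reagent control, the alkenyl side acting as the large group. This comes back to the route at 16.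

Step 10: chemoselectivity between the two trisubstituted alkenes may be lost, or the peracid may attack the methyl-bearing face. The fallback sets out from 12, where the chain alkene is the only electron-rich one and the alkenyl triflate is inert. Shi epoxidation (fructose-derived ketone catalyst of the enantiomeric series that delivers oxygen to the required face, KHSO5, K2CO3, MeCN–H2O, 0 °C) gives ethyl 2-[(2R,3S)-2-methyl-3-{[(1R)-1-methyl-2-{[(trifluoromethyl)sulfonyl]oxy}cyclopent-2-en-1-yl]methyl}oxiran-2-yl]acetate F3. iBu2AlH at −78 °C gives (5R)-5-methyl-5-{[(2S,3R)-3-methyl-3-(2-oxoethyl)oxiran-2-yl]methyl}cyclopent-1-en-1-yl trifluoromethanesulfonate F4, which is used at once. The same CrCl2/NiCl2 ring closure gives the 8α,9α-epoxide of 16 F5, and acylation with 17 (Et3N, DMAP) comes back to the route at 19.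

Step 13: the ketone may enolise with β-elimination of 4-methoxybenzoate, or the isopropyl reagent may transfer a β-hydride and reduce the hindered ketone. The fallback sets out from 22. Isopropenylmagnesium bromide (CH2=C(CH3)MgBr) with CeCl3 in THF at −78 °C is an sp2 nucleophile that is less basic and cannot deliver a β-hydride. It should give the 4-isopropenyl analogue of 24, (1R,4S,5S,6S,8R,9S) F6. Hydrogenation of its 1,1-disubstituted alkene (H2, RhCl(PPh3)3, benzene, 25 °C) comes back to the route at 24.

Further compounds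
F1 | step 8 | (4R,8aR)-6,8a-dimethyl-1,2,4,5,8,8a-hexahydroazulen-4-ol | O[C@@H]1CC(C)=CC[C@@]2(C)CCC=C12
F2 | step 8 | (8aR)-6,8a-dimethyl-1,2,8,8a-tetrahydroazulen-4(5H)-one | O=C1CC(C)=CC[C@@]2(C)CCC=C12
F3 | step 10 | ethyl 2-[(2R,3S)-2-methyl-3-{[(1R)-1-methyl-2-{[(trifluoromethyl)sulfonyl]oxy}cyclopent-2-en-1-yl]methyl}oxiran-2-yl]acetate | CCOC(=O)C[C@@]1(C)O[C@H]1C[C@@]1(C)CCC=C1OS(=O)(=O)C(F)(F)F
F4 | step 10 | (5R)-5-methyl-5-{[(2S,3R)-3-methyl-3-(2-oxoethyl)oxiran-2-yl]methyl}cyclopent-1-en-1-yl trifluoromethanesulfonate | O=CC[C@@]1(C)O[C@H]1C[C@@]1(C)CCC=C1OS(=O)(=O)C(F)(F)F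
F5 | step 10 | 8α,9α-epoxide of 16, (1R,6S,8R,9S) | O[C@H]1C[C@@]2(C)O[C@H]2C[C@@]2(C)CCC=C12
F6 | step 13 | 4-isopropenyl analogue of 24, (1R,4S,5S,6S,8R,9S) | COc1ccc(C(=O)O[C@H]2C[C@@]3(C)O[C@H]3C[C@@]3(C)CC[C@@](O)(C(C)=C)[C@H]23)cc1
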